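**Retrosynthetic overview**
- Target ⇐ O18 desilylation and O3 acetylation ⇐ 13(16),14-diene built on C13 of a tricyclic δ-lactone (vinyl addition, then methylenation, which also frees the 8-OH).
- Key disconnection: trans-decalin plus cis-fused lactone ⇐ acyclic (2R,3R)-epoxy (4Z,8E)-dienoic tert-butyl ester. One cationic cascade sets C5, C8, C9 and C10; C3 and C4 come from the epoxide.
- The Z olefin encodes the unusual C9 configuration (side arm anti to the C10 methyl, cis to O8); the E olefin gives the trans ring fusion.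
- Epoxide ⇐ Sharpless epoxidation of the E-allylic alcohol made by SeO2 oxidation of the terminal prenyl group; chain ⇐ (2Z,6E)-farnesyl bromide + tert-butyl acetate; the 2Z acid ⇐ geranyl bromide + 3-methylbut-2-enoic acid.
- Ring order: ring A, then ring B, then the lactone ring, all in step 8.

Convention: labdane numbering C1–C20, α/β = below/above the usual drawing; the target is read as 3α-OAc, 4α-CH3, 4β-CH2OH (C18), 5β-H, 8α-CH3, 8β-OH, 9α-H (side arm β, anti to the 10α-CH3), i.e. (3R,4S,5S,8S,9R,10R).

**Route**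

Step 1
Reactants: 1 3-methylbut-2-enoic acid; 2 geranyl bromide, (2E)-1-bromo-3,7-dimethylocta-2,6-diene
Product: 5 (2Z,6E)-3,7,11-trimethyldodeca-2,6,10-trienoic acid, via dilithium dienolate 3 (not isolated), via dicopper dienolate 4 (not isolated)
Conditions: LiN(iPr)2 (2.1 equiv), THF, −78 to 0 °C; CuI (2.0 equiv), −78 °C; then 2, −78 °C to rt; aq. HCl
Reagents that add atoms: none
Why: γ-Allylation of a copper dienolate, in which the carboxylate-chelated cisoid dienolate is alkylated at the γ-carbon by the allylic bromide (SN2, geranyl E olefin untouched), placing the new chain cis to CO2H and so setting the 2Z olefin that later encodes C9.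

Step 2
Reactants: 5 (2Z,6E)-3,7,11-trimethyldodeca-2,6,10-trienoic acid
Product: 6 (2Z,6E)-3,7,11-trimethyldodeca-2,6,10-trien-1-ol
Conditions: LiAlH4, Et2O, 0 °C to rt
Reagents that add atoms: none
Why: Hydride reduction of the conjugated acid by 1,2-addition gives the allylic alcohol without changing either olefin geometry.

Step 3
Reactants: 6 (2Z,6E)-3,7,11-trimethyldodeca-2,6,10-trien-1-ol
Product: 7 (2Z,6E)-1-bromo-3,7,11-trimethyldodeca-2,6,10-triene
Conditions: PBr3 (0.4 equiv), Et2O, −10 °C; used crude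
Reagents that add atoms: phosphorus tribromide, BrP(Br)Br
Why: Alcohol-to-bromide conversion through the phosphite ester and SN2 displacement at the primary allylic carbon at low temperature keeps the 2Z geometry.

Step 4
Reactants: 7 (2Z,6E)-1-bromo-3,7,11-trimethyldodeca-2,6,10-triene; 8 tert-butyl acetate
Product: 10 tert-butyl (4Z,8E)-5,9,13-trimethyltetradeca-4,8,12-trienoate, via lithium enolate 9 (not isolated)
Conditions: 8, LiN(iPr)2, THF, −78 °C; then 7, DMPU, −78 to −20 °C
Reagents that add atoms: none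
Why: SN2 alkylation of the lithium ester enolate by the primary allylic bromide (enolate alkylation) adds the two-carbon arm whose ester later terminates the cyclization, with both olefin geometries retained.

Step 5
Reactants: 10 tert-butyl (4Z,8E)-5,9,13-trimethyltetradeca-4,8,12-trienoate
Product: 11 tert-butyl (4Z,8E,12E)-14-hydroxy-5,9,13-trimethyltetradeca-4,8,12-trienoate
Conditions: SeO2 (cat.), salicylic acid (cat.), tBuOOH, CH2Cl2, rt; stopped at partial conversion, 10 recycled
Reagents that add atoms: SeO2, O=[Se]=O (oxygen-transfer catalyst); tert-butyl hydroperoxide, CC(C)(C)OO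
Why: Catalytic SeO2 allylic oxidation (ene reaction, then [2,3]-sigmatropic shift) is selective for the E-methyl of the terminal, most electron-rich olefin, giving the 12E allylic alcohol that becomes the equatorial C18 hydroxymethyl.

Step 6
Reactants: 11 tert-butyl (4Z,8E,12E)-14-hydroxy-5,9,13-trimethyltetradeca-4,8,12-trienoate
Product: 12 tert-butyl (4Z,8E)-11-[(2R,3R)-3-(hydroxymethyl)-3-methyloxiran-2-yl]-5,9-dimethylundeca-4,8-dienoate
Conditions: Ti(OiPr)4 (10 mol %), D-(−)-diethyl tartrate (12 mol %), tBuOOH, 4 Å molecular sieves, CH2Cl2, −20 °C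
Reagents that add atoms: tert-butyl hydroperoxide, CC(C)(C)OO
Why: Sharpless asymmetric epoxidation touches only the allylic-alcohol olefin, and the D-(−)-tartrate delivers oxygen to the face giving the (2R,3R)-epoxide, which fixes C3 (retained) and C4 (inverted on ring closure).

Step 7
Reactants: 12 tert-butyl (4Z,8E)-11-[(2R,3R)-3-(hydroxymethyl)-3-methyloxiran-2-yl]-5,9-dimethylundeca-4,8-dienoate
Product: 13 tert-butyl (4Z,8E)-11-[(2R,3R)-3-{[tert-butyl(dimethyl)silyl]oxymethyl}-3-methyloxiran-2-yl]-5,9-dimethylundeca-4,8-dienoate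
Conditions: TBSCl, imidazole, DMF, 0 °C to rt
Reagents that add atoms: tert-butyldimethylsilyl chloride, CC(C)(C)[Si](C)(C)Cl
Why: Silyl ether formation masks O18 so that only O3 is acetylated later and removes a competing hydroxyl nucleophile from the cyclization.

Step 8
Reactants: 13 tert-butyl (4Z,8E)-11-[(2R,3R)-3-{[tert-butyl(dimethyl)silyl]oxymethyl}-3-methyloxiran-2-yl]-5,9-dimethylundeca-4,8-dienoate
Product: 14 3α-hydroxy-18-[(tert-butyldimethylsilyl)oxy]-14,15,16-trinorlabdan-13,8β-olide (5β-H, 9α-H, 10α-CH3; δ-lactone cis-fused to ring B)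
Conditions: MeAlCl2 (2.5 equiv), CH2Cl2, −94 to −78 °C; aq. NaHCO3
Reagents that add atoms: none
Why: Proposed new method: the MeAlCl2-activated epoxide is opened at C4 with inversion by the 8E olefin through a chair, the C10 cation is taken by the 4Z olefin through a second chair, and the ester carbonyl oxygen closes on C8 anti to the new C9–C10 bond before the dialkoxycarbenium ion loses isobutene, so that anti addition across both olefins (Stork–Eschenmoser) makes the E olefin give the trans-decalin and the Z olefin put the C9 side arm axial, anti to the C10 methyl and cis to O8; the closest known chemistry is Lewis-acid epoxide-initiated cation–olefin polycyclization combined with carboxyl-terminated polyene lactonization.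

Step 9
Reactants: 14 3α-hydroxy-18-[(tert-butyldimethylsilyl)oxy]-14,15,16-trinorlabdan-13,8β-olide
Product: 15 cyclic hemiketal (8β,13-epoxy-13-vinyl-13ξ-ol form, C13 epimers) of the vinyl ketone; 3α-OH, 18-OTBS
Conditions: CH2=CHMgBr (2.3 equiv), THF, −78 °C; aq. NH4Cl at −78 °C
Reagents that add atoms: vinylmagnesium bromide, C=C[Mg]Br
Why: Acyl addition arrested at the tetrahedral stage, since the first equivalent only deprotonates O3 and the second adds once to the lactone carbonyl to give a magnesium hemiketalate that is stable at −78 °C and returns the mono-adduct on work-up.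

Step 10
Reactants: 15 cyclic hemiketal of the vinyl ketone
Product: 17 18-[(tert-butyldimethylsilyl)oxy]labda-13(16),14-diene-3α,8β-diol (5β-H, 9α-H, 10α-CH3), via open-chain hydroxy enone 16 (not isolated)
Conditions: Ph3PCH3Br (6 equiv), KOtBu (5.5 equiv), THF, 0 °C to rt
Reagents that add atoms: methyltriphenylphosphonium bromide, C[P+](c1ccccc1)(c1ccccc1)c1ccccc1.[Br-]
Why: Under base the hemiketal opens to the vinyl ketone 16, which is trapped by Wittig methylenation at C13 (1,2-addition of the non-stabilised ylide) to give the 2-substituted 1,3-diene and free the tertiary 8-OH without touching a stereocentre.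

Step 11
Reactants: 17 18-[(tert-butyldimethylsilyl)oxy]labda-13(16),14-diene-3α,8β-diol
Product: 18 3α-acetoxy-18-[(tert-butyldimethylsilyl)oxy]labda-13(16),14-dien-8β-ol
Conditions: Ac2O, pyridine, rt
Reagents that add atoms: acetic anhydride, CC(=O)OC(C)=O
Why: Pyridine-mediated acylation esterifies only the equatorial secondary 3-OH, because the tertiary 8-OH is inert under these conditions and O18 is silylated.

Step 12
Reactants: 18 3α-acetoxy-18-[(tert-butyldimethylsilyl)oxy]labda-13(16),14-dien-8β-ol
Product: 19 target, 3α-acetoxylabda-13(16),14-diene-8β,18-diol = (1S,2R,4aR,5R,6S,8aS)-6-hydroxy-1-(hydroxymethyl)-1,4a,6-trimethyl-5-(3-methylidenepent-4-en-1-yl)decahydronaphthalen-2-yl acetate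
Conditions: HF·pyridine, THF/pyridine, 0 °C to rt
Reagents that add atoms: none
Why: Desilylation by acidic fluoride cleaves the Si–O bond without forming an alkoxide, which avoids O3 to O18 acetyl migration and leaves the diene, tertiary alcohol and acetate intact.

**Compound list**
1 | 3-methylbut-2-enoic acid | CC(C)=CC(=O)O | starting material
2 | geranyl bromide, (2E)-1-bromo-3,7-dimethylocta-2,6-diene | CC(C)=CCC/C(C)=C/CBr | starting material
3 | dilithium dienolate of 1, Li2(C5H6O2) | C=C(C)C=C([O-])[O-].[Li+].[Li+] | intermediate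
4 | dicopper dienolate of 1, Cu2(C5H6O2) | C=C(C)C=C(O[Cu])O[Cu] | intermediate
5 | (2Z,6E)-3,7,11-trimethyldodeca-2,6,10-trienoic acid | CC(C)=CCC/C(C)=C/CC/C(C)=C\C(=O)O | intermediate
6 | (2Z,6E)-3,7,11-trimethyldodeca-2,6,10-trien-1-ol | CC(C)=CCC/C(C)=C/CC/C(C)=C\CO | intermediate
7 | (2Z,6E)-1-bromo-3,7,11-trimethyldodeca-2,6,10-triene | CC(C)=CCC/C(C)=C/CC/C(C)=C\CBr | intermediate
8 | tert-butyl acetate | CC(=O)OC(C)(C)C | starting material
9 | lithium enolate of 8, LiOC(=CH2)OtBu | C=C([O-])OC(C)(C)C.[Li+] | intermediate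
10 | tert-butyl (4Z,8E)-5,9,13-trimethyltetradeca-4,8,12-trienoate | CC(C)=CCC/C(C)=C/CC/C(C)=C\CCC(=O)OC(C)(C)C | intermediate
11 | tert-butyl (4Z,8E,12E)-14-hydroxy-5,9,13-trimethyltetradeca-4,8,12-trienoate | OC/C(C)=C/CC/C(C)=C/CC/C(C)=C\CCC(=O)OC(C)(C)C | intermediate
12 | tert-butyl (4Z,8E)-11-[(2R,3R)-3-(hydroxymethyl)-3-methyloxiran-2-yl]-5,9-dimethylundeca-4,8-dienoate | OC[C@@]1(C)O[C@@H]1CC/C(C)=C/CC/C(C)=C\CCC(=O)OC(C)(C)C | intermediate
13 | TBS ether of 12 | CC(C)(C)[Si](C)(C)OC[C@@]1(C)O[C@@H]1CC/C(C)=C/CC/C(C)=C\CCC(=O)OC(C)(C)C | intermediate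
14 | 3α-hydroxy-18-TBSO-14,15,16-trinorlabdan-13,8β-olide (5β-H, 9α-H, 10α-CH3) | O=C3CC[C@@H]1[C@]2(C)CC[C@@H](O)[C@](C)(CO[Si](C)(C)C(C)(C)C)[C@H]2CC[C@]1(C)O3 | intermediate
15 | cyclic hemiketal of 16 (13-vinyl, C13 epimers) | C=CC3(O)CC[C@@H]1[C@]2(C)CC[C@@H](O)[C@](C)(CO[Si](C)(C)C(C)(C)C)[C@H]2CC[C@]1(C)O3 | intermediate
16 | 3α,8β-dihydroxy-18-TBSO-16-norlabd-14-en-13-one (open-chain vinyl ketone) | C=CC(=O)CC[C@@H]1[C@]2(C)CC[C@@H](O)[C@](C)(CO[Si](C)(C)C(C)(C)C)[C@H]2CC[C@]1(C)O | intermediate
17 | 18-TBSO-labda-13(16),14-diene-3α,8β-diol | C=CC(=C)CC[C@@H]1[C@]2(C)CC[C@@H](O)[C@](C)(CO[Si](C)(C)C(C)(C)C)[C@H]2CC[C@]1(C)O | intermediate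
18 | 3α-acetoxy-18-TBSO-labda-13(16),14-dien-8β-ol | C=CC(=C)CC[C@@H]1[C@]2(C)CC[C@@H](OC(C)=O)[C@](C)(CO[Si](C)(C)C(C)(C)C)[C@H]2CC[C@]1(C)O | intermediate
19 | 3α-acetoxylabda-13(16),14-diene-8β,18-diol (CNP0313672.1) | C=CC(=C)CC[C@@H]1[C@]2(C)CC[C@@H](OC(C)=O)[C@](C)(CO)[C@H]2CC[C@]1(C)O | target

**Totals and risks**

Total step count: 12. Longest linear sequence: 12 (from 1 and 2 to 19).

Steps most likely to fail:

Step 8 (key cascade). Risks are semipinacol rearrangement of the siloxy epoxide, arrest after ring A, and elimination instead of lactonization. The fallback sets out from 13 and returns at 14. Cp2TiCl (from Cp2TiCl2 and Mn, with 2,4,6-collidine and TMSCl, THF, rt, acidic work-up) opens the epoxide homolytically at C4. The tertiary radical closes rings A and B by two 6-endo additions through the same chair folding and ends by loss of hydrogen, giving tert-butyl 3α-hydroxy-18-TBSO-14,15,16-trinorlabd-8(17)-en-13-oate F2. Camphorsulfonic acid in CH2Cl2 then protonates the exocyclic olefin, and the ester closes on the C8 cation from the side of the axial side arm with loss of isobutene, giving 14.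

Step 1 (γ- versus α-alkylation and the Z:E ratio). The fallback sets out from 2 and returns at 6. LiCH2C≡CLi (propyne, n-BuLi, TMEDA) is alkylated by 2 at its sp3 carbon, and the remaining acetylide is quenched with paraformaldehyde to give (6E)-7,11-dimethyldodeca-6,10-dien-2-yn-1-ol F1. Fe(acac)3-catalysed, alkoxide-directed syn-carbomagnesiation with MeMgBr (THF, −78 to 0 °C) puts methyl on C3 syn to the new hydrogen, which is the 2Z olefin, and gives 6 directly without passing through 5.

Step 9 (over-addition or conjugate addition to the liberated enone; this fallback also bypasses step 10). The fallback sets out from 14 and returns at 17. iBu2AlH (CH2Cl2, −78 °C) reduces the lactone to the lactol 3α-hydroxy-18-TBSO-14,15,16-trinorlabdane 8β,13-lactol F3. Dimethyl (1-diazo-2-oxopropyl)phosphonate with K2CO3 in MeOH homologates its latent C13 aldehyde to the terminal alkyne 18-TBSO-15,16-dinorlabd-13-yne-3α,8β-diol F4. Enyne cross-metathesis with ethylene (second-generation Grubbs catalyst (H2IMes)(PCy3)Cl2Ru=CHPh, CH2=CH2 1 atm, toluene, 60 °C) converts the alkyne into the 2-substituted 1,3-diene 17.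

**Further compounds**
F1 | step 1 | (6E)-7,11-dimethyldodeca-6,10-dien-2-yn-1-ol | CC(C)=CCC/C(C)=C/CCC#CCO
F2 | step 8 | tert-butyl 3α-hydroxy-18-TBSO-14,15,16-trinorlabd-8(17)-en-13-oate (9α-H, side arm β) | CC(C)(C)OC(=O)CC[C@@H]1[C@]2(C)CC[C@@H](O)[C@](C)(CO[Si](C)(C)C(C)(C)C)[C@H]2CCC1=C
F3 | step 9 | 3α-hydroxy-18-TBSO-14,15,16-trinorlabdane 8β,13-lactol (C13 epimers) | OC3CC[C@@H]1[C@]2(C)CC[C@@H](O)[C@](C)(CO[Si](C)(C)C(C)(C)C)[C@H]2CC[C@]1(C)O3
F4 | step 9 | 18-TBSO-15,16-dinorlabd-13-yne-3α,8β-diol | C#CCC[C@@H]1[C@]2(C)CC[C@@H](O)[C@](C)(CO[Si](C)(C)C(C)(C)C)[C@H]2CC[C@]1(C)O
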